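Ring B is a phloroglucinol whose C1 and C5 bear the identical rings A and C on either side of C6–O. The array C2(O)–C1(aryl)–C6(O)–C5(aryl) is the skeleton of a head-to-tail arylketene dimer, so only C3(H)–C4(O) is missing. Everything rests on a Danheiser benzannulation. Racemic 3-benzyloxy-2,4-diarylcyclobutenone 11 is heated with (triisopropylsilyloxy)acetylene 16. The ynol ether is inserted between the carbonyl carbon and the aryl-bearing sp2 carbon, C2–C3 and C4–C5 form, and ring B closes with three differentiated oxygens. Both biaryl bonds are the aryl–CH2 bonds of one arylacetic acid. Benzyl ethers mask the seven final hydroxyls, and MOM ethers mark the two sulfation sites.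

Key step: step 7

Numbering and shorthand: ring B is C1 (ring A), C2 (O), C3 (H), C4 (O), C5 (ring C), C6 (O). Ar = 2,4-bis(benzyloxy)-6-(methoxymethoxy)phenyl.
Assumption 1: the target SMILES defines no configuration at the two biaryl axes, so none is controlled and the thermally equilibrated rotamer mixture is accepted.
Assumption 2: the aryl hydrogen sulfates 25 and 26 are handled as sodium salts and drawn in the neutral acid form of the target. The free acid is released only at the very end on a cold H+ resin.

Step 1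
Reactants: 1 2,4,6-trihydroxyacetophenone; 2 benzyl bromide
Product: 3 1-[2,4-bis(benzyloxy)-6-hydroxyphenyl]ethan-1-one
Conditions: BnBr (2.1 equiv), K2CO3, DMF, 60 °C
Reagents that add atoms: benzyl bromide 2, BrCc1ccccc1
Why: Williamson etherification in which the para and one ortho phenoxide react while the last ortho OH stays locked in a hydrogen bond to the acetyl carbonyl, which singles out the future sulfation site.

Step 2
Reactants: 3 1-[2,4-bis(benzyloxy)-6-hydroxyphenyl]ethan-1-one; 4 chloromethyl methyl ether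
Product: 5 1-[2,4-bis(benzyloxy)-6-(methoxymethoxy)phenyl]ethan-1-one
Conditions: NaH, MOMCl, DMF, 0 °C to rt
Reagents that add atoms: chloromethyl methyl ether 4, COCCl
Why: Irreversible deprotonation with NaH breaks the chelate and the phenoxide is alkylated by MOMCl (Williamson-type acetal formation), placing a base-stable, acid-labile group orthogonal to benzyl.

Step 3
Reactants: 5 1-[2,4-bis(benzyloxy)-6-(methoxymethoxy)phenyl]ethan-1-one
Product: 7 [2,4-bis(benzyloxy)-6-(methoxymethoxy)phenyl]acetic acid, via thiomorpholide 6 (not isolated)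
Conditions: S8, morpholine, 130 °C; then KOH, EtOH–H2O, reflux; acidify to pH 4 at 0 °C
Reagents that add atoms: sulfur, S1SSSSSSS1, and morpholine, C1COCCN1 (both end up in 6 only); potassium hydroxide, [K+].[OH-]; water, O
Why: The Willgerodt–Kindler reaction followed by alkaline thioamide hydrolysis moves the oxidised carbon to the chain end under purely basic conditions that benzyl ethers and MOM acetals tolerate, and the telescoped form is standard practice for arylacetic acids.

Step 4
Reactants: 7 [2,4-bis(benzyloxy)-6-(methoxymethoxy)phenyl]acetic acid (two molecules)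
Product: 10 racemic 2,4-bis[2,4-bis(benzyloxy)-6-(methoxymethoxy)phenyl]-3-hydroxycyclobut-2-en-1-one, via acid chloride 8 (not isolated), via arylketene 9 (not isolated)
Conditions: Me2C=C(Cl)NMe2, CH2Cl2, 0 °C; then Et3N (3 equiv), 0 to 40 °C; MeOH quench; extraction into aq. Na2CO3, re-acidification to pH 4
Reagents that add atoms: 1-chloro-N,N,2-trimethylprop-1-en-1-amine, CC(C)=C(Cl)N(C)C (chlorine of 8 only)
Why: Neutral chloroenamine activation spares the MOM acetals, Et3N dehydrochlorinates 8 to arylketene 9, and head-to-tail aldoketene dimerisation (the route to 3-hydroxycyclobutenones known for phenylacetyl chloride) with excess amine and a methanol quench funnels lactone-type dimers and O-acylated enol into the strongly acidic conjugated enol 10, whose two tautomers are identical and whose C4 stereocentre forms racemic and is erased in step 7.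

Step 5
Reactants: 10 racemic 2,4-diaryl-3-hydroxycyclobut-2-en-1-one; 2 benzyl bromide
Product: 11 racemic 3-(benzyloxy)-2,4-bis[2,4-bis(benzyloxy)-6-(methoxymethoxy)phenyl]cyclobut-2-en-1-one
Conditions: BnBr (1.05 equiv), Cs2CO3, DMF, 0 °C to rt
Reagents that add atoms: benzyl bromide 2, BrCc1ccccc1
Why: This is a Williamson-type O-alkylation of a vinylogous carboxylate, in which carbon alkylation would build a quaternary centre next to a 2,6-disubstituted aryl group and break the conjugation, so the caesium enolate reacts at oxygen and the degenerate enol gives one regioisomer, still racemic at C4.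

Step 6
Reactants: 12 acetylene; 13 triisopropylsilyl trifluoromethanesulfonate
Product: 16 (triisopropylsilyloxy)acetylene, via lithium acetylide 14 (not isolated), via lithium ethynolate 15 (not isolated)
Conditions: HC≡CH (excess), nBuLi, THF, −78 °C; LiOOtBu (preformed from tBuOOH and LiN(SiMe3)2), −78 to −20 °C; iPr3SiOTf, −78 to 0 °C; pentane work-up, distillation
Reagents that add atoms: tert-butyl hydroperoxide, CC(C)(C)OO (the ynol oxygen); triisopropylsilyl trifluoromethanesulfonate 13, CC(C)[Si](OS(=O)(=O)C(F)(F)F)(C(C)C)C(C)C; n-butyllithium, [Li]CCCC (lithium of 14 and 15 only)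
Why: Electrophilic oxygen transfer from lithium tert-butyl peroxide to a lithium acetylide gives the ynolate and the hard, bulky silyl triflate traps it on oxygen (the standard preparation of triisopropylsilyl ynol ethers), while excess dissolved acetylene and low temperature hold back disproportionation of 14.

Step 7
Reactants: 11 racemic 3-(benzyloxy)-2,4-diarylcyclobut-2-en-1-one; 16 (triisopropylsilyloxy)acetylene
Product: 21 3-(benzyloxy)-2,4-bis[2,4-bis(benzyloxy)-6-(methoxymethoxy)phenyl]-5-(triisopropylsilyloxy)phenol, via vinylketene 17 (not isolated), via alkenylcyclobutenone 18 (not isolated), via dienylketene 19 (not isolated), via cyclohexadienone 20 (not isolated)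
Conditions: 16 (3 equiv), PhMe, 110 °C, sealed tube, Ar
Reagents that add atoms: none
Why: Danheiser benzannulation, a cascade of pericyclic events: conrotatory 4π opening of 11 cuts the C(=O)–C(sp3) bond to give aryl(vinyl)ketene 17, and the polarised ynol ether adds [2+2] across the ketene C=C, its nucleophilic CH carbon bonding to the ketene carbonyl carbon (C2–C3) and its siloxy carbon to the aryl-bearing α-carbon, the former sp2 C2 of 11 (C4–C5), to give 18. A second 4π opening cuts the old carbonyl–Cα bond (C2 to C5) and delivers dienylketene 19, whose disrotatory 6π electrocyclisation rejoins the ketene carbon to the former sp3 carbon (C1–C2) and thereby closes ring B, after which tautomerisation of 20 gives phenol 21. The closest known reactions are the annulations of substituted cyclobutenones with triisopropylsilyl ynol ethers to resorcinol monosilyl ethers and the thermal opening of 3-alkoxy-2,4-diarylcyclobutenones near this temperature. No stereocentre is created, and those of 11, 18 and 20 vanish on aromatisation. The only selectivity needed is the orientation of the [2+2] step, which the oxygen-donor polarisation of 16 against the electrophilic ketene carbon fixes, so that the oxygens on C2, C4 and C6 end up mutually meta and each carries a different group (H, silyl, benzyl). Both ortho positions of each aryl group carry oxygen, so the usual escape of a 4-arylcyclobutenone, 6π closure onto the arene to a naphthol, cannot aromatise and stays reversible, and the unsubstituted alkyne terminus keeps the crowded [2+2] transition state as small as possible.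

Step 8
Reactants: 21 benzannulation phenol; 2 benzyl bromide
Product: 23 1,3,5-tris(benzyloxy)-2,4-bis[2,4-bis(benzyloxy)-6-(methoxymethoxy)phenyl]benzene, via monobenzylated silyl ether 22 (not isolated)
Conditions: BnBr (3 equiv), K2CO3, DMF, rt; then Bu4NF (THF), rt, same flask
Reagents that add atoms: benzyl bromide 2, BrCc1ccccc1
Why: Williamson benzylation of the free C2 phenol is followed by fluoride-triggered desilylative benzylation of the C4 silyl ether in the same flask, an order that never exposes a free resorcinol dianion and so limits C-benzylation at C3.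

Step 9
Reactants: 23 heptabenzyl bis-MOM terphenyl
Product: 24 2',4,4',4'',6,6',6''-heptakis(benzyloxy)-[1,1':3',1''-terphenyl]-2,2''-diol
Conditions: 3 M aq. HCl, MeOH–THF, 45 °C
Reagents that add atoms: none
Why: Acid-catalysed acetal exchange (MOM cleavage) with methanol takes up the formaldehyde unit as dimethoxymethane and leaves aryl benzyl ethers untouched.

Step 10
Reactants: 24 heptabenzyl terphenyldiol
Product: 25 2',4,4',4'',6,6',6''-heptakis(benzyloxy)-[1,1':3',1''-terphenyl]-2,2''-diyl bis(hydrogen sulfate)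
Conditions: SO3·pyridine (excess), pyridine, 45 °C; then Na+ ion-exchange resin
Reagents that add atoms: sulfur trioxide pyridine complex, O=S(=O)([O-])[n+]1ccccc1
Why: O-sulfation of phenols with the mild SO3·pyridine complex meets only the two wanted free hydroxyls, and the cation exchange removes pyridinium, which would inhibit benzyl ether hydrogenolysis in the next step.

Step 11
Reactants: 25 heptabenzyl bis(hydrogen sulfate)
Product: 26 2',4,4',4'',6,6',6''-heptahydroxy-[1,1':3',1''-terphenyl]-2,2''-diyl bis(hydrogen sulfate) (CNP0320583.0)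
Conditions: H2 (1 atm), 10% Pd/C, MeOH–THF, rt, air excluded; then H+ ion-exchange resin, 0 °C, lyophilisation
Reagents that add atoms: none
Why: Catalytic hydrogenolysis cleaves the seven aryl benzyl ethers while aryl sulfate monoesters are inert to it, and cold proton exchange then gives the acid form.

Compound list
1 | 2,4,6-trihydroxyacetophenone | CC(=O)c1c(O)cc(O)cc1O | starting material
2 | benzyl bromide | BrCc1ccccc1 | starting material
3 | 1-[2,4-bis(benzyloxy)-6-hydroxyphenyl]ethan-1-one | CC(=O)c1c(O)cc(OCc2ccccc2)cc1OCc1ccccc1 | intermediate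
4 | chloromethyl methyl ether | COCCl | starting material
5 | 1-[2,4-bis(benzyloxy)-6-(methoxymethoxy)phenyl]ethan-1-one | CC(=O)c1c(OCOC)cc(OCc2ccccc2)cc1OCc1ccccc1 | intermediate
6 | 2-[2,4-bis(benzyloxy)-6-(methoxymethoxy)phenyl]-1-(morpholin-4-yl)ethane-1-thione | S=C(Cc1c(OCOC)cc(OCc2ccccc2)cc1OCc1ccccc1)N1CCOCC1 | intermediate
7 | [2,4-bis(benzyloxy)-6-(methoxymethoxy)phenyl]acetic acid | OC(=O)Cc1c(OCOC)cc(OCc2ccccc2)cc1OCc1ccccc1 | intermediate
8 | [2,4-bis(benzyloxy)-6-(methoxymethoxy)phenyl]acetyl chloride | ClC(=O)Cc1c(OCOC)cc(OCc2ccccc2)cc1OCc1ccccc1 | intermediate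
9 | [2,4-bis(benzyloxy)-6-(methoxymethoxy)phenyl]ketene | O=C=Cc1c(OCOC)cc(OCc2ccccc2)cc1OCc1ccccc1 | intermediate
10 | racemic 2,4-bis(Ar)-3-hydroxycyclobut-2-en-1-one | O=C1C(c2c(OCOC)cc(OCc3ccccc3)cc2OCc2ccccc2)=C(O)C1c1c(OCOC)cc(OCc2ccccc2)cc1OCc1ccccc1 | intermediate
11 | racemic 3-(benzyloxy)-2,4-bis(Ar)cyclobut-2-en-1-one | O=C1C(c2c(OCOC)cc(OCc3ccccc3)cc2OCc2ccccc2)=C(OCc2ccccc2)C1c1c(OCOC)cc(OCc2ccccc2)cc1OCc1ccccc1 | intermediate
12 | acetylene | C#C | starting material
13 | triisopropylsilyl trifluoromethanesulfonate | CC(C)[Si](OS(=O)(=O)C(F)(F)F)(C(C)C)C(C)C | starting material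
14 | lithium acetylide | [Li+].[C-]#C | intermediate
15 | lithium ethynolate | [Li+].[O-]C#C | intermediate
16 | (triisopropylsilyloxy)acetylene | C#CO[Si](C(C)C)(C(C)C)C(C)C | intermediate
17 | 3-(benzyloxy)-2,4-bis(Ar)buta-1,3-dien-1-one, terminal aryl trans to the ketene unit | O=C=C(c1c(OCOC)cc(OCc2ccccc2)cc1OCc1ccccc1)/C(OCc1ccccc1)=C/c1c(OCOC)cc(OCc2ccccc2)cc1OCc1ccccc1 | intermediate
18 | racemic 4-(Ar)-4-[1-(benzyloxy)-2-(Ar)ethenyl]-3-(triisopropylsilyloxy)cyclobut-2-en-1-one | O=C1C=C(O[Si](C(C)C)(C(C)C)C(C)C)C1(c1c(OCOC)cc(OCc2ccccc2)cc1OCc1ccccc1)/C(OCc1ccccc1)=C/c1c(OCOC)cc(OCc2ccccc2)cc1OCc1ccccc1 | intermediate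
19 | 5-(benzyloxy)-4,6-bis(Ar)-3-(triisopropylsilyloxy)hexa-1,3,5-trien-1-one, ketenyl and alkenyl groups cis on the central alkene | O=C=C/C(O[Si](C(C)C)(C(C)C)C(C)C)=C(c1c(OCOC)cc(OCc2ccccc2)cc1OCc1ccccc1)\C(OCc1ccccc1)=C\c1c(OCOC)cc(OCc2ccccc2)cc1OCc1ccccc1 | intermediate
20 | racemic 5-(benzyloxy)-4,6-bis(Ar)-3-(triisopropylsilyloxy)cyclohexa-2,4-dien-1-one | O=C1C=C(O[Si](C(C)C)(C(C)C)C(C)C)C(c2c(OCOC)cc(OCc3ccccc3)cc2OCc2ccccc2)=C(OCc2ccccc2)C1c1c(OCOC)cc(OCc2ccccc2)cc1OCc1ccccc1 | intermediate
21 | 3-(benzyloxy)-2,4-bis(Ar)-5-(triisopropylsilyloxy)phenol | Oc1cc(O[Si](C(C)C)(C(C)C)C(C)C)c(-c2c(OCOC)cc(OCc3ccccc3)cc2OCc2ccccc2)c(OCc2ccccc2)c1-c1c(OCOC)cc(OCc2ccccc2)cc1OCc1ccccc1 | intermediate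
22 | [3,5-bis(benzyloxy)-2,4-bis(Ar)phenoxy]triisopropylsilane | CC(C)[Si](C(C)C)(C(C)C)Oc1cc(OCc2ccccc2)c(-c2c(OCOC)cc(OCc3ccccc3)cc2OCc2ccccc2)c(OCc2ccccc2)c1-c1c(OCOC)cc(OCc2ccccc2)cc1OCc1ccccc1 | intermediate
23 | 1,3,5-tris(benzyloxy)-2,4-bis(Ar)benzene | COCOc1cc(OCc2ccccc2)cc(OCc2ccccc2)c1-c1c(OCc2ccccc2)cc(OCc2ccccc2)c(-c2c(OCOC)cc(OCc3ccccc3)cc2OCc2ccccc2)c1OCc1ccccc1 | intermediate
24 | 2',4,4',4'',6,6',6''-heptakis(benzyloxy)-[1,1':3',1''-terphenyl]-2,2''-diol | Oc1cc(OCc2ccccc2)cc(OCc2ccccc2)c1-c1c(OCc2ccccc2)cc(OCc2ccccc2)c(-c2c(O)cc(OCc3ccccc3)cc2OCc2ccccc2)c1OCc1ccccc1 | intermediate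
25 | 2',4,4',4'',6,6',6''-heptakis(benzyloxy)-[1,1':3',1''-terphenyl]-2,2''-diyl bis(hydrogen sulfate) | O=S(=O)(O)Oc1cc(OCc2ccccc2)cc(OCc2ccccc2)c1-c1c(OCc2ccccc2)cc(OCc2ccccc2)c(-c2c(OS(=O)(=O)O)cc(OCc3ccccc3)cc2OCc2ccccc2)c1OCc1ccccc1 | intermediate
26 | 2',4,4',4'',6,6',6''-heptahydroxy-[1,1':3',1''-terphenyl]-2,2''-diyl bis(hydrogen sulfate) | O=S(=O)(O)Oc1cc(O)cc(O)c1-c1c(O)cc(O)c(-c2c(O)cc(O)cc2OS(=O)(=O)O)c1O | target

Total step count: 11. Longest linear sequence: 10 (steps 1–5 and 7–11). Step 6 is a one-step side branch.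

Steps most likely to fail

Step 7. Bimolecular capture of the very crowded aryl(vinyl)ketene may be slower than three competing processes:
- reclosure of the ketene to the cyclobutenone
- attack of a neighbouring acetal or ether oxygen on the ketene
- the thermal oxygen-to-carbon silyl shift of the ynol ether

The fallback replaces annulation by cross-coupling. It sets out from chloromethyl methyl ether 4, which protects commercial 3,5-bis(benzyloxy)phenol (iPr2NEt, CH2Cl2) as 1,3-bis(benzyloxy)-5-(methoxymethoxy)benzene F1. MOM-directed ortho-lithiation (nBuLi, THF, 0 °C) at the position between OMOM and OBn gives [2,4-bis(benzyloxy)-6-(methoxymethoxy)phenyl]lithium F2, and ZnCl2 converts it into [2,4-bis(benzyloxy)-6-(methoxymethoxy)phenyl]zinc chloride F3. Commercial 1,3,5-tris(benzyloxy)benzene is iodinated twice (N-iodosuccinimide, MeCN) to 1,3,5-tris(benzyloxy)-2,4-diiodobenzene F4. A double Negishi coupling of F4 with F3 (Pd2(dba)3, RuPhos, THF, 70 °C), a catalyst system made for tetra-ortho-substituted biaryls, comes back to the route at 23.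

Step 4. Three things may go wrong:
- the dimerisation may close through oxygen instead of carbon
- the enolate may be over-acylated
- the acyl chloride may be attacked by the neighbouring MOM oxygen, with loss of that protecting group

The fallback makes the same four-membered ring by a ketene plus ynol ether [2+2] under neutral conditions. It sets out from 7.
- Alkylation (EtI, K2CO3, DMF) gives ethyl [2,4-bis(benzyloxy)-6-(methoxymethoxy)phenyl]acetate F5.
- Enolisation and phosphorylation (LiN(iPr)2, ClP(O)(OEt)2, THF, −78 °C) give the ketene acetal phosphate, 2-aryl-1-ethoxyethenyl diethyl phosphate F6 (E/Z mixture).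
- A further portion of LiN(iPr)2 eliminates phosphate to give 1,5-bis(benzyloxy)-2-(ethoxyethynyl)-3-(methoxymethoxy)benzene F7.
- Heating F7 (PhMe, 110 °C) lets part of it lose ethene by retro-ene reaction to arylketene 9. Arylketene 9 is caught regiospecifically by the remaining F7 to give racemic 3-ethoxy-2,4-bis(Ar)cyclobut-2-en-1-one F8.
- Nucleophilic de-ethylation of this vinylogous ester (PhSNa, DMF, 50 °C), with the stabilised cyclobutenolate as leaving group, comes back to the route at 10.

Step 6. Three things may go wrong: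
- monolithium acetylide may disproportionate on warming before oxygen transfer is complete
- the unsubstituted ynolate may be silylated on carbon instead of oxygen
- material may be lost on isolation through volatility

The fallback uses a carbon-capped ynol ether as an acetylene surrogate and removes the cap after the annulation. It sets out from 13 and commercial (trimethylsilyl)acetylene. Treatment with nBuLi gives lithium (trimethylsilyl)acetylide F9, which cannot disproportionate. LiOOtBu converts it into lithium (trimethylsilyl)ethynolate F10, and 13 silylates it on oxygen to trimethyl{[(triisopropylsilyl)oxy]ethynyl}silane F11. Heating F11 with 11 as in step 7 should give 3-(benzyloxy)-2,4-bis(Ar)-5-(triisopropylsilyloxy)-6-(trimethylsilyl)phenol F12. In F12 the C3–Si bond lies ortho or para to all three ring B oxygens, so mild ipso-protodesilylation (CF3CO2H, 1 equiv, CH2Cl2, −20 °C) should remove it before the MOM acetals react. This comes back to the route at 21.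

Further compounds
F1 | step 7 | 1,3-bis(benzyloxy)-5-(methoxymethoxy)benzene | COCOc1cc(OCc2ccccc2)cc(OCc2ccccc2)c1
F2 | step 7 | [2,4-bis(benzyloxy)-6-(methoxymethoxy)phenyl]lithium | [Li]c1c(OCOC)cc(OCc2ccccc2)cc1OCc1ccccc1
F3 | step 7 | [2,4-bis(benzyloxy)-6-(methoxymethoxy)phenyl]zinc chloride | Cl[Zn]c1c(OCOC)cc(OCc2ccccc2)cc1OCc1ccccc1
F4 | step 7 | 1,3,5-tris(benzyloxy)-2,4-diiodobenzene | Ic1c(OCc2ccccc2)cc(OCc2ccccc2)c(I)c1OCc1ccccc1
F5 | step 4 | ethyl [2,4-bis(benzyloxy)-6-(methoxymethoxy)phenyl]acetate | CCOC(=O)Cc1c(OCOC)cc(OCc2ccccc2)cc1OCc1ccccc1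
F6 | step 4 | 2-[2,4-bis(benzyloxy)-6-(methoxymethoxy)phenyl]-1-ethoxyethenyl diethyl phosphate (E/Z mixture) | CCOC(=Cc1c(OCOC)cc(OCc2ccccc2)cc1OCc1ccccc1)OP(=O)(OCC)OCC
F7 | step 4 | 1,5-bis(benzyloxy)-2-(ethoxyethynyl)-3-(methoxymethoxy)benzene | CCOC#Cc1c(OCOC)cc(OCc2ccccc2)cc1OCc1ccccc1
F8 | step 4 | racemic 3-ethoxy-2,4-bis[2,4-bis(benzyloxy)-6-(methoxymethoxy)phenyl]cyclobut-2-en-1-one | O=C1C(c2c(OCOC)cc(OCc3ccccc3)cc2OCc2ccccc2)=C(OCC)C1c1c(OCOC)cc(OCc2ccccc2)cc1OCc1ccccc1
F9 | step 6 | lithium (trimethylsilyl)acetylide | [Li+].[C-]#C[Si](C)(C)C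
F10 | step 6 | lithium (trimethylsilyl)ethynolate | [Li+].[O-]C#C[Si](C)(C)C
F11 | step 6 | trimethyl{[(triisopropylsilyl)oxy]ethynyl}silane | C[Si](C)(C)C#CO[Si](C(C)C)(C(C)C)C(C)C
F12 | step 6 | 3-(benzyloxy)-2,4-bis[2,4-bis(benzyloxy)-6-(methoxymethoxy)phenyl]-5-(triisopropylsilyloxy)-6-(trimethylsilyl)phenol | Oc1c([Si](C)(C)C)c(O[Si](C(C)C)(C(C)C)C(C)C)c(-c2c(OCOC)cc(OCc3ccccc3)cc2OCc2ccccc2)c(OCc2ccccc2)c1-c1c(OCOC)cc(OCc2ccccc2)cc1OCc1ccccc1
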